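**Retrosynthetic overview**
1. Target 26 ⇐ triol 25 by acetylation of the equatorial 7β-OH; 25 ⇐ C12 aldehyde 19 by two Wittig olefinations (C12=C13, then C14=C15).
2. The C6, C7 and C8 oxygens come from the C7=C8 alkene of the drimane core: allylic oxidation at C6, α-face hydride (6β-OH), α-face osmylation (8α-OH, 8β-CH3), then oxidation/reduction at C7 (7α → 7β).
3. C12 comes from a one-carbon homologation of drimenal 6 (methoxymethylene Wittig) and is carried as a dimethyl acetal.
4. The strategy rests on rings A and B (C1–C10, trans-fused, 5α-H) with the C10 methyl, the 9β carbon C11 and the C8 methyl. This is a chair–chair folded head-to-tail farnesyl chain, so a drimenol synthase closes ring A (bond C4–C5) and then ring B (bond C9–C10) in one cascade, farnesyl diphosphate 3 → (−)-drimenol 5.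
5. Diphosphate 3 is made from (2E,6E)-farnesol 1 in two steps.

Key step: step 3

Remark: drimane/labdane numbering is used throughout (C11 on C9, C12–C16 in the side chain, C17 on C8); β is the face of the C10 methyl group.
Remark: the drimenol synthase is taken to be of the bifunctional cyclase–phosphatase type, which removes the diphosphate of drimenyl diphosphate by hydrolysis at phosphorus, so O11 of the substrate stays in drimenol and the leaving group is counted as two orthophosphate ions.

Step 1
Reactants: 1 (2E,6E)-farnesol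
Product: 2 (2E,6E)-farnesyl chloride
Conditions: N-chlorosuccinimide, Me2S, CH2Cl2, −40 → 0 °C
Reagents that add atoms: N-chlorosuccinimide, O=C1CCC(=O)N1Cl
Why: Corey–Kim chlorination, in which the alcohol is activated on the chlorosulfonium reagent and chloride displaces dimethyl sulfoxide at the primary allylic carbon by SN2 at low temperature, so the 2E alkene is kept and no allylic transposition is expected.

Step 2
Reactants: 2 (2E,6E)-farnesyl chloride
Product: 3 (2E,6E)-farnesyl diphosphate, tris(ammonium) salt
Conditions: (n-Bu4N)3HP2O7, MeCN, rt; then cation exchange (Dowex 50W-X8, NH4+ form, aq. NH4HCO3/i-PrOH), cellulose chromatography, lyophilisation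
Reagents that add atoms: tris(tetrabutylammonium) hydrogen diphosphate, CCCC[N+](CCCC)(CCCC)CCCC.CCCC[N+](CCCC)(CCCC)CCCC.CCCC[N+](CCCC)(CCCC)CCCC.OP(=O)([O-])OP(=O)([O-])[O-]; ammonium hydrogen carbonate, [NH4+].OC([O-])=O
Why: SN2 diphosphorylation of a primary allylic chloride by the soluble diphosphate anion in dry acetonitrile should give the allylic diphosphate without transposition, and cation exchange gives the water-soluble ammonium salt that the enzyme accepts.

Step 3
Reactants: 3 (2E,6E)-farnesyl diphosphate, tris(ammonium) salt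
Product: 5 (−)-drimenol, via drimenyl diphosphate 4 (not isolated)
Conditions: recombinant drimenol synthase (bifunctional cyclase–phosphatase type, expressed in E. coli, purified), Tris·HCl buffer pH 8.0, MgCl2, dithiothreitol, 30 °C, pentane overlay
Reagents that add atoms: none
Why: An active-site acid of the cyclase domain protonates C3 of the chair–chair folded chain, the C4 cation is captured by the C5=C10 alkene and the resulting C10 cation by the C8=C9 alkene, a base removes H-7 to leave the C7=C8 alkene, and the phosphatase domain then hydrolyses the diphosphate ester at phosphorus to free the C11 alcohol. The closest known reaction type is the protonation-initiated polyene cyclisation of terpene cyclases of the squalene–hopene kind, and this is the native reaction of a drimenol synthase. Ring A closes by 6-endo-trig attack of the C5=C10 alkene on C4 (bond C4–C5) and ring B by 6-endo-trig attack of the C8=C9 alkene on C10 (bond C9–C10). C5, C10 and C9 are set together: anti addition across the two E alkenes in the chair–chair fold gives the trans ring fusion (5α-H, 10β-CH3) and the equatorial 9β-CH2O arm, and the chiral pocket binds only one enantiomeric fold, which fixes the absolute configuration. The step needs regioselective termination (loss of H-7 rather than a C12 methyl proton or H-9, and no water capture at C8) and retention of the C11–O bond; the E,E geometry of the substrate secures the relative configuration, the Mg2+-bound diphosphate anchors C11 away from the cationic centres, and the placement of the enzyme base secures the C7=C8 alkene.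

Step 4
Reactants: 5 (−)-drimenol
Product: 6 drimenal (drim-7-en-11-al)
Conditions: Dess–Martin periodinane, NaHCO3, CH2Cl2, 0 °C → rt; used crude
Reagents that add atoms: none
Why: Dess–Martin oxidation under bicarbonate buffer takes the primary alcohol to the aldehyde without acid or strong base, so the C9 stereocentre and the position of the C7=C8 alkene should be kept.

Step 5
Reactants: 6 drimenal; 7 (methoxymethyl)triphenylphosphonium chloride
Product: 9 12-methoxy-13,14,15,16-tetranorlabda-7,11-diene (E/Z mixture), via (methoxymethylene)triphenylphosphorane 8 (not isolated)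
Conditions: 7, KN(SiMe3)2, THF, 0 °C; then 6, −78 → 0 °C
Reagents that add atoms: none
Why: Wittig methoxymethylenation, in which the non-stabilised ylide should add to the formyl carbon at −78 °C faster than it removes the shielded axial C9–H, giving the enol ether with C9 intact (both alkene isomers converge in step 6).

Step 6
Reactants: 9 12-methoxy-13,14,15,16-tetranorlabda-7,11-diene
Product: 10 12,12-dimethoxy-13,14,15,16-tetranorlabd-7-ene
Conditions: MeOH, pyridinium p-toluenesulfonate (cat.), rt
Reagents that add atoms: methanol, CO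
Why: acid-catalysed addition of methanol to the enol ether (protonation at C11, capture of the C12 oxocarbenium ion) gives the dimethyl acetal under conditions too mild to move the trisubstituted C7=C8 alkene.

Step 7
Reactants: 10 12,12-dimethoxy-13,14,15,16-tetranorlabd-7-ene
Product: 11 12,12-dimethoxy-13,14,15,16-tetranorlabd-7-en-6-one
Conditions: CrO3, 3,5-dimethylpyrazole, CH2Cl2, −20 °C
Reagents that add atoms: chromium trioxide, O=[Cr](=O)=O
Why: chromium-mediated allylic oxidation attacks the only allylic methylene, C6, and gives the conjugated 7-en-6-one as is usual for drim-7-enes, while the tertiary C9–H is shielded and the acetal should survive the non-aqueous low-temperature conditions.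

Step 8
Reactants: 11 12,12-dimethoxy-13,14,15,16-tetranorlabd-7-en-6-one
Product: 12 12,12-dimethoxy-13,14,15,16-tetranorlabd-7-en-6β-ol
Conditions: NaBH4, CeCl3·7H2O, MeOH, −20 → 0 °C
Reagents that add atoms: none
Why: Luche 1,2-reduction, in which hydride reaches C6 from the α face because the β face is blocked by the axial methyl groups on C4 and C10, which sets the axial 6β-hydroxyl.

Step 9
Reactants: 12 12,12-dimethoxy-13,14,15,16-tetranorlabd-7-en-6β-ol
Product: 13 12,12-dimethoxy-6β-(triethylsilyloxy)-13,14,15,16-tetranorlabd-7-ene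
Conditions: Et3SiOTf (1.2 equiv), 2,6-lutidine, CH2Cl2, −78 °C
Reagents that add atoms: triethylsilyl trifluoromethanesulfonate, CC[Si](CC)(CC)OS(=O)(=O)C(F)(F)F
Why: silylation with a silyl triflate and a hindered pyridine base caps the hindered 6β-hydroxyl at −78 °C, where O-silylation is far faster than activation of the dimethyl acetal.

Step 10
Reactants: 13 12,12-dimethoxy-6β-(triethylsilyloxy)-13,14,15,16-tetranorlabd-7-ene
Product: 14 12,12-dimethoxy-6β-(triethylsilyloxy)-13,14,15,16-tetranorlabdane-7α,8α-diol
Conditions: OsO4 (10 mol %), N-methylmorpholine N-oxide, MeSO2NH2, acetone/t-BuOH/H2O, rt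
Reagents that add atoms: osmium tetroxide, O=[Os](=O)(=O)=O; N-methylmorpholine N-oxide, C[N+]1([O-])CCOCC1; water, O
Why: Upjohn dihydroxylation, a syn addition to the C7=C8 alkene from the α face (anti to the 6β-silyloxy group and the C10 methyl group), sets 8α-OH/8β-CH3 and gives the 7α,8α-diol.

Step 11
Reactants: 14 12,12-dimethoxy-6β-(triethylsilyloxy)-13,14,15,16-tetranorlabdane-7α,8α-diol
Product: 15 8α-hydroxy-12,12-dimethoxy-6β-(triethylsilyloxy)-13,14,15,16-tetranorlabdan-7-one
Conditions: 2-iodoxybenzoic acid, DMSO, rt → 40 °C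
Reagents that add atoms: none
Why: oxidation with 2-iodoxybenzoic acid converts the secondary 7α-hydroxyl of a 1,2-diol to the ketone without C–C cleavage, the tertiary 8α-hydroxyl cannot be oxidised, and the equatorial C6–H is poorly aligned for enolisation so the 6β centre is kept.

Step 12
Reactants: 15 8α-hydroxy-12,12-dimethoxy-6β-(triethylsilyloxy)-13,14,15,16-tetranorlabdan-7-one
Product: 16 12,12-dimethoxy-6β-(triethylsilyloxy)-13,14,15,16-tetranorlabdane-7β,8α-diol
Conditions: NaBH4, MeOH/THF, −20 °C (protic, cold, to suppress 6 → 7 silyl migration)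
Reagents that add atoms: none
Why: borohydride reduction of the cyclohexanone by axial hydride delivery from the open α face (the β face is flanked by the axial 8β-methyl and 6β-silyloxy groups) should give the equatorial 7β-hydroxyl, which inverts C7 relative to the osmylation product.

Step 13
Reactants: 16 12,12-dimethoxy-6β-(triethylsilyloxy)-13,14,15,16-tetranorlabdane-7β,8α-diol
Product: 17 12,12-dimethoxy-6β-(triethylsilyloxy)-7β,8α-bis(trimethylsilyloxy)-13,14,15,16-tetranorlabdane
Conditions: N-(trimethylsilyl)imidazole (excess), CH2Cl2, rt → 40 °C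
Reagents that add atoms: N-(trimethylsilyl)imidazole, C[Si](C)(C)n1ccnc1
Why: O-silylation with a silyl imidazole, a strong silyl donor that is not a Lewis acid, caps the secondary 7β- and the tertiary 8α-hydroxyl without touching the dimethyl acetal, and the cap on O8 prevents later lactol formation or oxa-Michael closure onto C12.

Step 14
Reactants: 17 12,12-dimethoxy-6β-(triethylsilyloxy)-7β,8α-bis(trimethylsilyloxy)-13,14,15,16-tetranorlabdane
Product: 19 6β-(triethylsilyloxy)-7β,8α-bis(trimethylsilyloxy)-13,14,15,16-tetranorlabdan-12-al, via N-(1-methoxyalkyl)collidinium triflate 18 (not isolated)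
Conditions: Et3SiOTf, 2,4,6-collidine, CH2Cl2, 0 °C; then H2O
Reagents that add atoms: water, O (carbonyl oxygen of 19); 2,4,6-collidine, Cc1cc(C)nc(C)c1, and triethylsilyl trifluoromethanesulfonate, CC[Si](CC)(CC)OS(=O)(=O)C(F)(F)F (atoms in 18 only)
Why: silyl triflate/collidine cleavage of an aldehyde dimethyl acetal (collidinium N,O-acetal, then hydrolysis) releases the C12 aldehyde under non-acidic conditions that should leave the three silyl ethers in place.

Step 15
Reactants: 19 6β-(triethylsilyloxy)-7β,8α-bis(trimethylsilyloxy)-13,14,15,16-tetranorlabdan-12-al; 20 2-(triphenylphosphoranylidene)propanal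
Product: 21 (12E)-6β-(triethylsilyloxy)-7β,8α-bis(trimethylsilyloxy)-15-norlabd-12-en-14-al
Conditions: toluene, 90 °C
Reagents that add atoms: none
Why: Wittig olefination with a formyl-stabilised ylide is under thermodynamic control and should give the (E)-2-methyl-2-enal, with C11 and the formyl group trans across the new C12=C13 bond.

Step 16
Reactants: 21 (12E)-6β-(triethylsilyloxy)-7β,8α-bis(trimethylsilyloxy)-15-norlabd-12-en-14-al; 22 methyltriphenylphosphonium bromide
Product: 24 (12E)-6β-(triethylsilyloxy)-7β,8α-bis(trimethylsilyloxy)labda-12,14-diene, via methylenetriphenylphosphorane 23 (not isolated)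
Conditions: 22, KN(SiMe3)2, THF, 0 °C; then 21, −78 → 0 °C
Reagents that add atoms: none
Why: Wittig methylenation of the enal carbonyl (1,2-addition) installs C15 and completes the conjugated 12E,14-diene without touching the C12=C13 geometry.

Step 17
Reactants: 24 (12E)-6β-(triethylsilyloxy)-7β,8α-bis(trimethylsilyloxy)labda-12,14-diene
Product: 25 (12E)-labda-12,14-diene-6β,7β,8α-triol
Conditions: Bu4NF, THF, rt → 40 °C
Reagents that add atoms: none
Why: fluoride-mediated desilylation removes the two trimethylsilyl ethers and the hindered triethylsilyl ether under non-acidic conditions, which avoids acid-induced cyclisation of the 8-hydroxy diene to an 8,13-ether.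

Step 18
Reactants: 25 (12E)-labda-12,14-diene-6β,7β,8α-triol
Product: 26 (12E)-6β,8α-dihydroxylabda-12,14-dien-7β-yl acetate (CNP0225877.1)
Conditions: Ac2O (1.2 equiv), pyridine, 0 °C → rt
Reagents that add atoms: acetic anhydride, CC(=O)OC(C)=O
Why: selective acylation, in which only the equatorial secondary 7β-hydroxyl should react because the 6β-hydroxyl is shielded by the syn-axial methyl groups on C4, C10 and C8 and the 8α-hydroxyl is tertiary, the selectivity known for 6β,7β-diols of this labdane type.

**Compound list**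
1 | (2E,6E)-farnesol | CC(C)=CCC/C(C)=C/CC/C(C)=C/CO | starting material
2 | (2E,6E)-farnesyl chloride | CC(C)=CCC/C(C)=C/CC/C(C)=C/CCl | intermediate
3 | (2E,6E)-farnesyl diphosphate, tris(ammonium) salt | CC(C)=CCC/C(C)=C/CC/C(C)=C/COP(=O)([O-])OP(=O)([O-])[O-].[NH4+].[NH4+].[NH4+] | intermediate
4 | drimenyl diphosphate (enzyme-bound, ammonium counter-ions) | [O-]P(=O)([O-])OP(=O)([O-])OC[C@H]1C(C)=CC[C@H]2C(C)(C)CCC[C@@]21C.[NH4+].[NH4+].[NH4+] | intermediate
5 | (−)-drimenol, (5S,9S,10S)-drim-7-en-11-ol | OC[C@H]1C(C)=CC[C@H]2C(C)(C)CCC[C@@]21C | intermediate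
6 | drimenal, drim-7-en-11-al | O=C[C@H]1C(C)=CC[C@H]2C(C)(C)CCC[C@@]21C | intermediate
7 | (methoxymethyl)triphenylphosphonium chloride | COC[P+](c1ccccc1)(c1ccccc1)c1ccccc1.[Cl-] | starting material
8 | (methoxymethylene)triphenylphosphorane | COC=P(c1ccccc1)(c1ccccc1)c1ccccc1 | intermediate
9 | 12-methoxy-13,14,15,16-tetranorlabda-7,11-diene (E/Z mixture) | COC=C[C@H]1C(C)=CC[C@H]2C(C)(C)CCC[C@@]21C | intermediate
10 | 12,12-dimethoxy-13,14,15,16-tetranorlabd-7-ene | COC(OC)C[C@H]1C(C)=CC[C@H]2C(C)(C)CCC[C@@]21C | intermediate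
11 | 12,12-dimethoxy-13,14,15,16-tetranorlabd-7-en-6-one | COC(OC)C[C@H]1C(C)=CC(=O)[C@H]2C(C)(C)CCC[C@@]21C | intermediate
12 | 12,12-dimethoxy-13,14,15,16-tetranorlabd-7-en-6β-ol | COC(OC)C[C@H]1C(C)=C[C@@H](O)[C@H]2C(C)(C)CCC[C@@]21C | intermediate
13 | 12,12-dimethoxy-6β-(triethylsilyloxy)-13,14,15,16-tetranorlabd-7-ene | COC(OC)C[C@H]1C(C)=C[C@@H](O[Si](CC)(CC)CC)[C@H]2C(C)(C)CCC[C@@]21C | intermediate
14 | 12,12-dimethoxy-6β-(triethylsilyloxy)-13,14,15,16-tetranorlabdane-7α,8α-diol | COC(OC)C[C@H]1[C@](C)(O)[C@H](O)[C@@H](O[Si](CC)(CC)CC)[C@H]2C(C)(C)CCC[C@@]21C | intermediate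
15 | 8α-hydroxy-12,12-dimethoxy-6β-(triethylsilyloxy)-13,14,15,16-tetranorlabdan-7-one | COC(OC)C[C@H]1[C@](C)(O)C(=O)[C@@H](O[Si](CC)(CC)CC)[C@H]2C(C)(C)CCC[C@@]21C | intermediate
16 | 12,12-dimethoxy-6β-(triethylsilyloxy)-13,14,15,16-tetranorlabdane-7β,8α-diol | COC(OC)C[C@H]1[C@](C)(O)[C@@H](O)[C@@H](O[Si](CC)(CC)CC)[C@H]2C(C)(C)CCC[C@@]21C | intermediate
17 | 12,12-dimethoxy-6β-(triethylsilyloxy)-7β,8α-bis(trimethylsilyloxy)-13,14,15,16-tetranorlabdane | COC(OC)C[C@H]1[C@](C)(O[Si](C)(C)C)[C@@H](O[Si](C)(C)C)[C@@H](O[Si](CC)(CC)CC)[C@H]2C(C)(C)CCC[C@@]21C | intermediate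
18 | N-(1-methoxyalkyl)-2,4,6-collidinium triflate from 17 (C12 epimers) | COC(C[C@H]1[C@](C)(O[Si](C)(C)C)[C@@H](O[Si](C)(C)C)[C@@H](O[Si](CC)(CC)CC)[C@H]2C(C)(C)CCC[C@@]21C)[n+]1c(C)cc(C)cc1C.[O-]S(=O)(=O)C(F)(F)F | intermediate
19 | 6β-(triethylsilyloxy)-7β,8α-bis(trimethylsilyloxy)-13,14,15,16-tetranorlabdan-12-al | O=CC[C@H]1[C@](C)(O[Si](C)(C)C)[C@@H](O[Si](C)(C)C)[C@@H](O[Si](CC)(CC)CC)[C@H]2C(C)(C)CCC[C@@]21C | intermediate
20 | 2-(triphenylphosphoranylidene)propanal | CC(C=O)=P(c1ccccc1)(c1ccccc1)c1ccccc1 | starting material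
21 | (12E)-6β-(triethylsilyloxy)-7β,8α-bis(trimethylsilyloxy)-15-norlabd-12-en-14-al | O=C/C(C)=C/C[C@H]1[C@](C)(O[Si](C)(C)C)[C@@H](O[Si](C)(C)C)[C@@H](O[Si](CC)(CC)CC)[C@H]2C(C)(C)CCC[C@@]21C | intermediate
22 | methyltriphenylphosphonium bromide | C[P+](c1ccccc1)(c1ccccc1)c1ccccc1.[Br-] | starting material
23 | methylenetriphenylphosphorane | C=P(c1ccccc1)(c1ccccc1)c1ccccc1 | intermediate
24 | (12E)-6β-(triethylsilyloxy)-7β,8α-bis(trimethylsilyloxy)labda-12,14-diene | C=C/C(C)=C/C[C@H]1[C@](C)(O[Si](C)(C)C)[C@@H](O[Si](C)(C)C)[C@@H](O[Si](CC)(CC)CC)[C@H]2C(C)(C)CCC[C@@]21C | intermediate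
25 | (12E)-labda-12,14-diene-6β,7β,8α-triol | C=C/C(C)=C/C[C@H]1[C@](C)(O)[C@@H](O)[C@@H](O)[C@H]2C(C)(C)CCC[C@@]21C | intermediate
26 | (12E)-6β,8α-dihydroxylabda-12,14-dien-7β-yl acetate (CNP0225877.1) | C=C/C(C)=C/C[C@H]1[C@](C)(O)[C@@H](OC(C)=O)[C@@H](O)[C@H]2C(C)(C)CCC[C@@]21C | target

**Step count and risks**
Total step count: 18. Longest linear sequence: 18 steps (1 → 26); the three phosphorus reagents 7, 20 and 22 are bought.

Steps most likely to fail:

Step 5. The basic ylide may enolise the β,γ-unsaturated aldehyde (epimerisation at C9 or migration of the alkene into conjugation) faster than it adds to the hindered formyl group. The fallback sets out from drimenal 6 and avoids basic reagents. Takai–Lombardo methylenation (Zn, CH2Br2, TiCl4, THF/CH2Cl2, 0 °C → rt) should give 13,14,15,16-tetranorlabda-7,11-diene F1. Hydroboration of the monosubstituted alkene with 9-borabicyclo[3.3.1]nonane (THF, rt) gives the B-alkyl-9-borabicyclononane F2, oxidised in the same flask (NaOH, H2O2) to 13,14,15,16-tetranorlabd-7-en-12-ol F3. Dess–Martin oxidation then gives 13,14,15,16-tetranorlabd-7-en-12-al F4, and HC(OMe)3/MeOH/pyridinium p-toluenesulfonate brings the route back at dimethyl acetal 10.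

Step 10. Osmylation of the trisubstituted alkene, which sits between the axial 6β-silyloxy group and C9, may be slow, and the hindered osmate ester may hydrolyse poorly, so that catalytic turnover stalls. The fallback sets out from silyl ether 13 and uses a RuO4-catalysed ketohydroxylation (RuCl3 cat., KHSO5 as the triple salt 2KHSO5·KHSO4·K2SO4, NaHCO3, EtOAc/MeCN/H2O, rt). The smaller, more electrophilic oxidant adds syn from the α face, and because C8 is fully substituted only C7 can become the ketone, so the route comes back directly at ketol 15 without diol 14 or the separate alcohol oxidation; no compound outside the list is made (F0).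

Step 15. The formyl-stabilised ylide is weakly nucleophilic, so the olefination may be sluggish, and at the temperature required the product enal may be olefinated a second time. The fallback sets out from aldehyde 19 and passes through the ester oxidation level. The more nucleophilic ethyl 2-(triphenylphosphoranylidene)propanoate (toluene, 80 °C) should give ethyl (12E)-6β-(triethylsilyloxy)-7β,8α-bis(trimethylsilyloxy)-15-norlabd-12-en-14-oate F5, which cannot react further with the ylide. Reduction with i-Bu2AlH (CH2Cl2, −78 °C) gives (12E)-6β-(triethylsilyloxy)-7β,8α-bis(trimethylsilyloxy)-15-norlabd-12-en-14-ol F6, and MnO2 (CH2Cl2, rt) brings the route back at enal 21.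

Further compounds
F1 | step 5 | 13,14,15,16-tetranorlabda-7,11-diene | C=C[C@H]1C(C)=CC[C@H]2C(C)(C)CCC[C@@]21C
F2 | step 5 | B-(13,14,15,16-tetranorlabd-7-en-12-yl)-9-borabicyclo[3.3.1]nonane | C(C[C@H]1C(C)=CC[C@H]2C(C)(C)CCC[C@@]21C)B1C2CCCC1CCC2
F3 | step 5 | 13,14,15,16-tetranorlabd-7-en-12-ol | OCC[C@H]1C(C)=CC[C@H]2C(C)(C)CCC[C@@]21C
F4 | step 5 | 13,14,15,16-tetranorlabd-7-en-12-al | O=CC[C@H]1C(C)=CC[C@H]2C(C)(C)CCC[C@@]21C
F0 | step 10 | none | none
F5 | step 15 | ethyl (12E)-6β-(triethylsilyloxy)-7β,8α-bis(trimethylsilyloxy)-15-norlabd-12-en-14-oate | CCOC(=O)/C(C)=C/C[C@H]1[C@](C)(O[Si](C)(C)C)[C@@H](O[Si](C)(C)C)[C@@H](O[Si](CC)(CC)CC)[C@H]2C(C)(C)CCC[C@@]21C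
F6 | step 15 | (12E)-6β-(triethylsilyloxy)-7β,8α-bis(trimethylsilyloxy)-15-norlabd-12-en-14-ol | OC/C(C)=C/C[C@H]1[C@](C)(O[Si](C)(C)C)[C@@H](O[Si](C)(C)C)[C@@H](O[Si](CC)(CC)CC)[C@H]2C(C)(C)CCC[C@@]21C
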